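## The problem

The target is a 3→8'' flavanone–flavone dimer. C3 of a naringenin unit (ring A is its phloroglucinol benzo ring, ring C the dihydropyranone, ring B the 4-hydroxyphenyl on C2) is bonded to C8'' of an apigenin unit (ring D benzo ring, ring E pyranone, ring F the 4-hydroxyphenyl on C2''). O7'', next to the junction, carries a hydrogen sulfate. The C3–C8'' bond is an sp3–sp2 bond flanked on ring D by two ortho oxygens (O1'' and O7''), so it is crowded and poorly suited to a late coupling on a finished flavanone. The two stereocentres, C2 (R) and C3 (S), are trans on ring C. Once C4 is a ketone, C3 is enolisable and settles into the trans arrangement dictated by C2, so C2 can control C3, but nothing in the molecule controls C2; its absolute configuration must come from the reaction that builds ring C. C2 can be lost by base-induced opening of ring C to a chalcone, the aryl sulfate monoester does not survive acid, the flavone enone can be over-reduced, and six phenols must be told apart (O7'' from O5'' and O4''', C8'' from C6''). The enabling feature is that O1 and C4 of ring C sit on adjacent carbons (C8a, C4a) of ring A. A ring A o-quinone methide carrying C4 at the aldehyde oxidation level supplies the O1–C8a–C4a–C4 oxadiene, and C2=C3 is then the alkene of a stilbene that already joins ring B to C8''. O1–C2 and C3–C4 can therefore form in one event, with the alkene geometry becoming the 2,3-trans relationship.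

## Retrosynthesis

**21 back to 20.** No skeletal bond is cut; the five O–benzyl bonds and the O–CH2CCl3 bond of a sulfate diester are restored. Sulfating the free hexaphenol could not be regioselective, and a sulfate monoester cannot be carried through acid steps. The 2,2,2-trichloroethyl diester is neutral, acid-stable and falls under the same reductive conditions as benzyl ethers. The forward step must spare the C2''=C3'' bond and the C4 ketone and must not epimerise C2 or C3.

**20 back to 19 and 18.** The C4 ketone is traced to the alcohol 19 and then to the methyl ether 18 (C4–H and O–CH3 restored). The ring-forming step delivers C4 as an ether, and keeping C4 reduced until late keeps C3–H non-acidic. The forward steps are a solvolysis that must not eliminate H3 and an oxidation that must not epimerise C3.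

**18 back to 13 and 15.** O1–C2 and C3–C4 are cut together, giving stilbene 13, salicylaldehyde 15 and trimethyl orthoformate (via acetal 16 and oxocarbenium ion 17). Cutting C3–C8'' instead would mean arylating a flavanone enolate at a doubly ortho-substituted carbon without absolute control. Cutting O1–C2 alone (oxa-Michael closure of an α-aryl chalcone) gives the trans isomer only as a racemate. The chosen cut removes ring C and both stereocentres at once and leaves two achiral partners. The forward reaction must place O1 on the carbon bearing ring B and select one alkene face. Because the alkene is very large, an open BINOL N-triflylphosphoramide is the first-choice chiral acid; a more confined imidodiphosphorimidate is the second.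

**13 back to 12, then to 8 and 11.** The S–O7'' bond is cut first, then the C8''–vinyl bond (Heck reaction). The sulfate is placed after the coupling so that the CCl3 group never meets zerovalent palladium under heat and base. An iodide is preferred to an 8-formyl group for olefination because C8 iodination of a 5,7-dialkoxyflavone is regioselective, and the Heck reaction gives the E alkene directly.

**8 back to 1.** The C8–I bond and the protecting-group pattern are traced to apigenin 1 (8 from 7, 6, 4, 3, 2). O7 is singled out because the 7-acetate of triacetate 2 is the most labile (giving 3). A methoxymethyl group holds O7 (4) while the acetates are exchanged for benzyl (6, via 5). Iodination is done on the 5,7-dialkoxy compound so that it goes to C8 and not C6 (7), and the methoxymethyl group is then removed (8).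

**11 back to 9 and 15 back to 14.** 4-Benzyloxystyrene 11 comes from 4-acetoxystyrene 9 by acetate-to-benzyl exchange through 4-vinylphenol 10. Aldehyde 15 comes from 2,4,6-trihydroxybenzaldehyde 14 by dibenzylation that stops at the hydrogen-bonded ortho hydroxyl.

## Roads not taken

**Alternative 1:** The cut is the flavone C2''=C3'' bond, so ring E closes last. A flavanone carrying ring D as an aryl ketone would be taken to the acylmethylenephosphorane A2. Its ylide carbon attacks the neighbouring 4-benzyloxybenzoate ester and expels triphenylphosphine oxide (intramolecular ester Wittig) to give A1, which is identical in constitution and configuration with 20.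
- Merits: flavone regiochemistry is fixed by construction, so neither the C6''/C8'' iodination question nor a coupling at a di-ortho-substituted iodide arises. Ring D before closure has no basic pyranone carbonyl to buffer an acid catalyst. In these respects this road is better.
- Weak points: it does not address the C3–C8'' bond or the stereocentres, so the ring C construction is still needed. The flavone is then built in four or five linear operations (ketone bromination, phosphonium salt, ylide, selective esterification of one of two ortho oxygens) on the most advanced, stereodefined material. The flavanone ketone with its acidic C3–H competes in the bromination and meets the ylide-forming base, which invites ring C opening and loss of C2. The trichloroethyl sulfate must also survive phosphine and base.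
- Comparison: the chosen plan sets against this regiochemical certainty a flavone taken intact from apigenin and joined convergently, with only three operations after the stereodefining step.

**Alternative 2:** The cut is C7''–C8'' of ring D, grown onto a preformed 2-aryl-4-pyranone. A non-nucleophilic base would deprotonate the CH2 on C6 of pyranone A4 (vinylogous enolate). This condenses with the ester of the β-keto ester on C5 (Claisen-type closure) and aromatises to the 5'',7''-dihydroxyflavone A3, which carries the ring A aryl ketone on the C8'' methylene.
- Merits: C8'' substitution is unambiguous. A3 offers O7'' as a free, unchelated phenol beside the chelated O5'', so the sulfate could be placed without the exchange of protecting groups that the chosen plan spends on this (steps 1 to 4 and 6). Here this road is clearly more economical.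
- Weak points: ring C must still be made from the deoxybenzoin by condensation with 4-benzyloxybenzaldehyde and oxa-Michael closure. That gives the trans flavanone under thermodynamic control but as a racemate; nothing controls C2, so a resolution or a poorly precedented asymmetric cyclisation of an α-aryl chalcone would be needed. A4 has three kinds of acidic C–H (β-keto ester, CH2 next to the ring A ketone, vinylogous CH2) and the least acidic must react. A4 itself needs a long de novo synthesis.
- Comparison: the chosen plan sets catalytic control of both stereocentres in the ring-forming step, and a commercial flavone, against the better phenol differentiation of this road.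

**Alternative 3:** The cut is C4''–C4a'', the aryl ketone bond of ring E. The (Z)-3-aryloxy-3-arylacrylic acid A6, attached through O1'' to ring D, would be converted by trifluoroacetic anhydride into a mixed anhydride. This acylates the only free ring D carbon ortho to that oxygen (intramolecular Friedel–Crafts acylation) to give the 7''-O-allyl biflavonoid A5.
- Merits: one free position means one regiochemical outcome. The allyl ether marks O7'' for late unmasking, so the sulfate diester is introduced after all acid- and palladium-mediated C–C bond formation. That is gentler on the sulfate than the chosen plan, where it passes through the key step and two further operations.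
- Weak points: as in Alternative 1, the stereocentres and the C3–C8'' bond must already be in place. The acylation runs under strongly acidic, electrophilic conditions in the presence of rings A and B, both more electron-rich than the position of ring D that must react, and of an enolisable flavanone. From A5 three more operations follow (deallylation, sulfation, hydrogenolysis), the first exposing the base-sensitive flavanone to zerovalent palladium and a nucleophile. The Z geometry of A6 must also be secured.
- Comparison: the chosen plan sets convergence and the use of intact apigenin against the later, safer sulfation of this road.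

Key step: step 11

Assumption: the target is drawn as the free aryl hydrogen sulfate; step 14 first gives its ammonium salt (the storable form), which is converted to the acid on an H+-form resin.

Assumption: the chiral acid is written as the (R)-BINOL-derived enantiomer; if the sense of induction proves opposite, the (S) catalyst is used.

Positions in steps 1 to 9 follow apigenin numbering (5, 7, 8, 4'); they become 5'', 7'', 8'' and 4''' in the dimer.

## Route

Step 1
Reactants: 1 apigenin
Product: 2 4',5,7-tri-O-acetylapigenin
Conditions: Ac2O, pyridine, rt → 60 °C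
Reagents that add atoms: acetic anhydride, CC(=O)OC(C)=O
Why: Peracetylation of phenols (O-acylation); the chelated 5-OH should also react under pyridine catalysis on gentle warming.

Step 2
Reactants: 2 4',5,7-tri-O-acetylapigenin
Product: 3 4',5-di-O-acetylapigenin (7-OH free)
Conditions: PhSH, imidazole, NMP, 0 °C → rt
Reagents that add atoms: none
Why: Thiolate transacylation should remove only the acetate of the most acidic phenol (O7, vinylogous to the C4 carbonyl and the best leaving phenoxide), a known regioselective 7-O-deacylation of flavone peracetates.

Step 3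
Reactants: 3 4',5-di-O-acetylapigenin
Product: 4 4',5-di-O-acetyl-7-O-(methoxymethyl)apigenin
Conditions: MOMCl, i-Pr2NEt, CH2Cl2, 0 °C → rt
Reagents that add atoms: chloromethyl methyl ether, COCCl
Why: O-Alkylation of the only free phenol (Williamson-type acetal formation) under a non-nucleophilic amine base, which should leave the aryl acetates untouched.

Step 4
Reactants: 4 4',5-di-O-acetyl-7-O-(methoxymethyl)apigenin
Product: 6 4',5-di-O-benzyl-7-O-(methoxymethyl)apigenin, via 7-O-(methoxymethyl)apigenin 5 (not isolated)
Conditions: K2CO3, MeOH/THF, rt; solvent exchange; BnBr, K2CO3, DMF, 60 °C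
Reagents that add atoms: benzyl bromide, BrCc1ccccc1
Why: Base-catalysed methanolysis of both aryl acetates followed by Williamson benzylation of the two phenoxides in one flask; the chelated 5-OH needs the heating in DMF, and the methoxymethyl acetal is stable to base.

Step 5
Reactants: 6 4',5-di-O-benzyl-7-O-(methoxymethyl)apigenin
Product: 7 4',5-di-O-benzyl-8-iodo-7-O-(methoxymethyl)apigenin
Conditions: NIS, TFA (0.2 equiv), MeCN, 0 °C → rt
Reagents that add atoms: N-iodosuccinimide, O=C1CCC(=O)N1I
Why: Electrophilic aromatic iodination; in 5,7-dialkoxyflavones C8 is the reactive position, C6 being flanked by two alkoxy groups, and ring F is deactivated by conjugation with the pyranone.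

Step 6
Reactants: 7 4',5-di-O-benzyl-8-iodo-7-O-(methoxymethyl)apigenin
Product: 8 4',5-di-O-benzyl-8-iodoapigenin (7-OH free)
Conditions: 3 M HCl, MeOH/THF, 50 °C
Reagents that add atoms: none
Why: Acid-catalysed acetal solvolysis removes the methoxymethyl group; benzyl ethers and the aryl iodide should be stable to dilute HCl in methanol.

Step 7
Reactants: 9 4-acetoxystyrene
Product: 11 4-benzyloxystyrene, via 4-vinylphenol 10 (not isolated)
Conditions: K2CO3, MeOH, rt; solvent exchange; BnBr, DMF, rt
Reagents that add atoms: benzyl bromide, BrCc1ccccc1
Why: Methanolysis of the aryl acetate gives the phenoxide, which is benzylated in the same flask (Williamson ether synthesis), so polymerisation-prone 4-vinylphenol is never isolated.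

Step 8
Reactants: 8 4',5-di-O-benzyl-8-iodoapigenin; 11 4-benzyloxystyrene
Product: 12 (E)-4',5-di-O-benzyl-8-[2-(4-benzyloxyphenyl)ethenyl]apigenin (7-OH free)
Conditions: Pd(OAc)2 (5 mol%), n-Bu4NCl, NaHCO3, DMF, 80 °C
Reagents that add atoms: none
Why: Mizoroki–Heck reaction under ligand-free conditions with an ammonium chloride; syn insertion and syn β-hydride elimination should give the E stilbene, and o-iodophenols are competent partners.

Step 9
Reactants: 12 (E)-4',5-di-O-benzyl-8-[2-(4-benzyloxyphenyl)ethenyl]apigenin
Product: 13 (E)-4',5-di-O-benzyl-8-[2-(4-benzyloxyphenyl)ethenyl]apigenin 7-O-(2,2,2-trichloroethyl sulfate)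
Conditions: Cl3CCH2OSO2Cl, Et3N, DMAP, THF, 0 °C → rt
Reagents that add atoms: 2,2,2-trichloroethyl chlorosulfate, ClS(=O)(=O)OCC(Cl)(Cl)Cl
Why: DMAP-catalysed O-sulfonylation of the phenoxide by the chlorosulfate gives the aryl trichloroethyl sulfate diester, a known masked aryl sulfate; it is installed after the Heck reaction so that the CCl3 group is not exposed to zerovalent palladium.

Step 10
Reactants: 14 2,4,6-trihydroxybenzaldehyde
Product: 15 2,4-bis(benzyloxy)-6-hydroxybenzaldehyde
Conditions: BnBr (2.05 equiv), K2CO3, DMF, 0 °C → rt
Reagents that add atoms: benzyl bromide, BrCc1ccccc1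
Why: Williamson benzylation of the 4-OH and one ortho OH; the remaining ortho OH is held in a hydrogen bond to the formyl group and should resist alkylation, as is known for this aldehyde.

Step 11
Reactants: 15 2,4-bis(benzyloxy)-6-hydroxybenzaldehyde; 13 (E)-stilbene trichloroethyl sulfate
Product: 18 (2R,3R,4R)-4-methoxyflavan carrying the protected flavon-8-yl group at C3, via dimethyl acetal 16 (not isolated), via oxocarbenium ion 17 (not isolated)
Conditions: 15 (1.5 equiv), HC(OMe)3 (2 equiv), (R)-3,3'-bis(2,4,6-triisopropylphenyl)-BINOL N-triflylphosphoramide (10 mol%), 5 Å MS, CHCl3, rt; then 13, −40 → −20 °C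
Reagents that add atoms: trimethyl orthoformate, COC(OC)OC
Why: The aldehyde and HC(OMe)3 give acetal 16, whose acid-induced loss of methanol produces the O-methyl oxocarbenium ion 17, the O-protonated form of a 4-methoxy o-quinone methide, held to the chiral phosphoramide anion by ion pairing and a hydrogen bond from its phenolic OH. Acting as a 1-oxadiene, 17 should add across the alkene of 13 in an inverse-electron-demand oxa-Diels–Alder reaction: the alkene carbon attached to C8'' bonds to the oxocarbenium carbon (C3–C4) while the phenolic oxygen captures the developing benzylic cation (O1–C2). The closest known reaction types are the acid-catalysed three-component chroman synthesis from salicylaldehydes, orthoformates and styrenes and the chiral Brønsted acid-catalysed [4+2] addition of o-quinone methides to styrenes. Ring C closes as a six-membered ring in this concerted but asynchronous [4+2] event. C2 and C3 are set relative to each other by the E geometry of the alkene through suprafacial addition (2,3-trans); a stepwise passage through the benzylic cation would converge on the same diequatorial pair. Their absolute sense is set by the chiral anion, which screens one face of 17 and, with the methoxy group turned away from the incoming ring D (3,4-trans), determines which alkene face is engaged; C4 is only a relay and is erased in step 13. The reaction needs O1 to end on the carbon bearing the 4-benzyloxyphenyl group, which is secured because that ring stabilises positive charge far better than ring D, twisted by its two ortho oxygens and deactivated by the sulfate diester.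

Step 12
Reactants: 18 (2R,3R,4R)-4-methoxyflavan
Product: 19 (2R,3R,4R)-flavan-4-ol (the C4 epimer, if formed, is carried on as well)
Conditions: TsOH·H2O (0.2 equiv), THF/H2O 4:1, 0 °C → rt
Reagents that add atoms: water, O
Why: SN1 solvolysis of the doubly activated benzylic methyl ether (ionisation assisted by O1 and the 5,7-dialkoxy ring A) with capture by water; low temperature and a large excess of water should favour capture over E1 loss of H3, and the C4 configuration is immaterial.

Step 13
Reactants: 19 (2R,3R,4R)-flavan-4-ol
Product: 20 (2R,3S)-pentabenzyl biflavonoid 7''-O-(2,2,2-trichloroethyl sulfate)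
Conditions: Dess–Martin periodinane, NaHCO3, CH2Cl2, 0 °C → rt
Reagents that add atoms: none
Why: Dess–Martin oxidation of the secondary benzylic alcohol to the aryl ketone under buffered, near-neutral conditions, so the newly acidic C3–H should not be epimerised; the 2,3-trans arrangement is also the thermodynamic one.

Step 14
Reactants: 20 (2R,3S)-pentabenzyl biflavonoid 7''-O-(2,2,2-trichloroethyl sulfate)
Product: 21 target, (2R,3S)-naringenin-(3→8'')-apigenin 7''-O-sulfate
Conditions: 10% Pd/C, HCO2NH4, MeOH/THF, rt; then H+-form cation-exchange resin, 0 °C
Reagents that add atoms: none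
Why: Catalytic transfer hydrogenolysis should cleave the five benzyl ethers and, by reductive fragmentation of the Cl3CCH2 group, the trichloroethyl ester, a known unmasking of such protected aryl sulfates; the neutral medium should leave C2, C3 and the sulfate monoester intact.

## Compound list

1 | apigenin, 5,7-dihydroxy-2-(4-hydroxyphenyl)-4H-chromen-4-one | O=c1cc(-c2ccc(O)cc2)oc2cc(O)cc(O)c12 | starting material
2 | 4',5,7-tri-O-acetylapigenin | O=c1cc(-c2ccc(OC(C)=O)cc2)oc2cc(OC(C)=O)cc(OC(C)=O)c12 | intermediate
3 | 4',5-di-O-acetylapigenin (7-hydroxy) | O=c1cc(-c2ccc(OC(C)=O)cc2)oc2cc(O)cc(OC(C)=O)c12 | intermediate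
4 | 4',5-di-O-acetyl-7-O-(methoxymethyl)apigenin | O=c1cc(-c2ccc(OC(C)=O)cc2)oc2cc(OCOC)cc(OC(C)=O)c12 | intermediate
5 | 7-O-(methoxymethyl)apigenin | O=c1cc(-c2ccc(O)cc2)oc2cc(OCOC)cc(O)c12 | intermediate
6 | 4',5-di-O-benzyl-7-O-(methoxymethyl)apigenin | O=c1cc(-c2ccc(OCc3ccccc3)cc2)oc2cc(OCOC)cc(OCc3ccccc3)c12 | intermediate
7 | 4',5-di-O-benzyl-8-iodo-7-O-(methoxymethyl)apigenin | O=c1cc(-c2ccc(OCc3ccccc3)cc2)oc2c(I)c(OCOC)cc(OCc3ccccc3)c12 | intermediate
8 | 4',5-di-O-benzyl-8-iodoapigenin, 5-(benzyloxy)-2-[4-(benzyloxy)phenyl]-7-hydroxy-8-iodo-4H-chromen-4-one | O=c1cc(-c2ccc(OCc3ccccc3)cc2)oc2c(I)c(O)cc(OCc3ccccc3)c12 | intermediate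
9 | 4-acetoxystyrene | C=Cc1ccc(OC(C)=O)cc1 | starting material
10 | 4-vinylphenol | C=Cc1ccc(O)cc1 | intermediate
11 | 4-benzyloxystyrene | C=Cc1ccc(OCc2ccccc2)cc1 | intermediate
12 | (E)-5-(benzyloxy)-2-[4-(benzyloxy)phenyl]-8-{2-[4-(benzyloxy)phenyl]ethenyl}-7-hydroxy-4H-chromen-4-one | O=c1cc(-c2ccc(OCc3ccccc3)cc2)oc2c(/C=C/c3ccc(OCc4ccccc4)cc3)c(O)cc(OCc3ccccc3)c12 | intermediate
13 | (E)-5-(benzyloxy)-2-[4-(benzyloxy)phenyl]-8-{2-[4-(benzyloxy)phenyl]ethenyl}-4-oxo-4H-chromen-7-yl 2,2,2-trichloroethyl sulfate | O=c1cc(-c2ccc(OCc3ccccc3)cc2)oc2c(/C=C/c3ccc(OCc4ccccc4)cc3)c(OS(=O)(=O)OCC(Cl)(Cl)Cl)cc(OCc3ccccc3)c12 | intermediate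
14 | 2,4,6-trihydroxybenzaldehyde | O=Cc1c(O)cc(O)cc1O | starting material
15 | 2,4-bis(benzyloxy)-6-hydroxybenzaldehyde | O=Cc1c(O)cc(OCc2ccccc2)cc1OCc1ccccc1 | intermediate
16 | 3,5-bis(benzyloxy)-2-(dimethoxymethyl)phenol (dimethyl acetal of 15) | COC(OC)c1c(O)cc(OCc2ccccc2)cc1OCc1ccccc1 | intermediate
17 | (E)-[2,4-bis(benzyloxy)-6-hydroxybenzylidene](methyl)oxonium ion, the O-protonated 4-methoxy o-quinone methide | C/[O+]=C/c1c(O)cc(OCc2ccccc2)cc1OCc1ccccc1 | intermediate
18 | 5-(benzyloxy)-2-[4-(benzyloxy)phenyl]-8-{(2R,3R,4R)-5,7-bis(benzyloxy)-2-[4-(benzyloxy)phenyl]-4-methoxychroman-3-yl}-4-oxo-4H-chromen-7-yl 2,2,2-trichloroethyl sulfate (2,3-trans, 3,4-trans) | CO[C@H]1c2c(OCc3ccccc3)cc(OCc3ccccc3)cc2O[C@@H](c2ccc(OCc3ccccc3)cc2)[C@@H]1c1c(OS(=O)(=O)OCC(Cl)(Cl)Cl)cc(OCc2ccccc2)c2c(=O)cc(-c3ccc(OCc4ccccc4)cc3)oc12 | intermediate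
19 | 5-(benzyloxy)-2-[4-(benzyloxy)phenyl]-8-{(2R,3R,4R)-5,7-bis(benzyloxy)-2-[4-(benzyloxy)phenyl]-4-hydroxychroman-3-yl}-4-oxo-4H-chromen-7-yl 2,2,2-trichloroethyl sulfate | O[C@H]1c2c(OCc3ccccc3)cc(OCc3ccccc3)cc2O[C@@H](c2ccc(OCc3ccccc3)cc2)[C@@H]1c1c(OS(=O)(=O)OCC(Cl)(Cl)Cl)cc(OCc2ccccc2)c2c(=O)cc(-c3ccc(OCc4ccccc4)cc3)oc12 | intermediate
20 | 5-(benzyloxy)-2-[4-(benzyloxy)phenyl]-8-{(2R,3S)-5,7-bis(benzyloxy)-2-[4-(benzyloxy)phenyl]-4-oxochroman-3-yl}-4-oxo-4H-chromen-7-yl 2,2,2-trichloroethyl sulfate (2,3-trans) | O=C1c2c(OCc3ccccc3)cc(OCc3ccccc3)cc2O[C@@H](c2ccc(OCc3ccccc3)cc2)[C@@H]1c1c(OS(=O)(=O)OCC(Cl)(Cl)Cl)cc(OCc2ccccc2)c2c(=O)cc(-c3ccc(OCc4ccccc4)cc3)oc12 | intermediate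
21 | 5-hydroxy-2-(4-hydroxyphenyl)-8-[(2R,3S)-5,7-dihydroxy-2-(4-hydroxyphenyl)-4-oxochroman-3-yl]-4-oxo-4H-chromen-7-yl hydrogen sulfate (2,3-trans) | O=C1c2c(O)cc(O)cc2O[C@@H](c2ccc(O)cc2)[C@@H]1c1c(OS(=O)(=O)O)cc(O)c2c(=O)cc(-c3ccc(O)cc3)oc12 | target

## Step count and least certain steps

Total: 14 steps. Longest linear sequence: 12 steps (1 to 6, 8, 9, 11 to 14, from apigenin).

**Step 11 (key step).** The chiral anion may discriminate the two alkene faces poorly for so large a partner. If both C4 epimers form from the same oxocarbenium face, they carry opposite configurations at C2 and C3, and enantiomeric purity is eroded once C4 is oxidised; the epimers therefore have to be checked or separated before step 12. The addition may also be slow, since the basic flavone carbonyl can buffer the acid and the alkene is hindered, and the orientation of addition may be partly reversed. Fallback: setting out from 13 and 15, the same three-component union is run with achiral Sc(OTf)3 and HC(OMe)3 in CH2Cl2, the documented catalyst type for this chroman synthesis. This should give the all-trans adduct as a racemate, that is 18 together with its mirror image, the (2S,3S,4S)-methoxyflavan F1. Preparative chromatography on a polysaccharide-based chiral stationary phase separates the two, and the route is rejoined at 18.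

**Step 12.** The C4 cation may lose H3 (E1 elimination) to a 3-aryl-2H-chromene, which destroys C3, or may be captured too slowly at the crowded centre. Fallback: setting out from 18, the methyl ether is oxidised directly with DDQ in wet CH2Cl2. Hydride abstraction from C4–H gives a methoxy-stabilised cation that water converts to the ketone, and even an enol ether formed by loss of H3 hydrolyses to the same ketone with C3 reset by C2. This fallback makes no new compound (F0) and rejoins the route at 20.

**Step 14.** The C2''=C3'' bond of ring E or the C4 ketone may be reduced before the last benzyl ether has gone, or the sulfate may be lost during prolonged reaction. Fallback: setting out from 20, zinc dust and HCO2NH4 in MeOH/THF remove only the trichloroethyl group and give the ammonium salt of the pentabenzyl biflavonoid 7''-sulfate F2. The benzyl ethers are then cleaved separately with H2 (1 atm) over Pd(OH)2/C in THF/MeOH, stopped as soon as debenzylation is complete, which returns to the route at 21.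

**Step 8.** Oxidative addition and insertion may stall at the electron-rich, di-ortho-substituted iodide, with hydrodeiodination taking over. Fallback: setting out from 11, cross-metathesis with vinylboronic acid pinacol ester (second-generation Grubbs catalyst, CH2Cl2, 40 °C) gives (E)-2-[2-(4-benzyloxyphenyl)ethenyl]-4,4,5,5-tetramethyl-1,3,2-dioxaborolane F3. Suzuki–Miyaura coupling of F3 with 8 (Pd(dppf)Cl2, K2CO3, dioxane/H2O, 80 °C) returns to the route at 12.

## Further compounds

F1 | step 11 | (2S,3S,4S) enantiomer of 18 | CO[C@@H]1c2c(OCc3ccccc3)cc(OCc3ccccc3)cc2O[C@H](c2ccc(OCc3ccccc3)cc2)[C@H]1c1c(OS(=O)(=O)OCC(Cl)(Cl)Cl)cc(OCc2ccccc2)c2c(=O)cc(-c3ccc(OCc4ccccc4)cc3)oc12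
F0 | step 12 | none | none
F2 | step 14 | ammonium 5-(benzyloxy)-2-[4-(benzyloxy)phenyl]-8-{(2R,3S)-5,7-bis(benzyloxy)-2-[4-(benzyloxy)phenyl]-4-oxochroman-3-yl}-4-oxo-4H-chromen-7-yl sulfate | O=C1c2c(OCc3ccccc3)cc(OCc3ccccc3)cc2O[C@@H](c2ccc(OCc3ccccc3)cc2)[C@@H]1c1c(OS(=O)(=O)[O-])cc(OCc2ccccc2)c2c(=O)cc(-c3ccc(OCc4ccccc4)cc3)oc12.[NH4+]
F3 | step 8 | (E)-2-[2-(4-benzyloxyphenyl)ethenyl]-4,4,5,5-tetramethyl-1,3,2-dioxaborolane | CC1(C)OB(/C=C/c2ccc(OCc3ccccc3)cc2)OC1(C)C
A1 | alternative 1 | (2R,3S)-pentabenzyl biflavonoid 7''-O-(2,2,2-trichloroethyl sulfate), identical with 20 | O=C1c2c(OCc3ccccc3)cc(OCc3ccccc3)cc2O[C@@H](c2ccc(OCc3ccccc3)cc2)[C@@H]1c1c(OS(=O)(=O)OCC(Cl)(Cl)Cl)cc(OCc2ccccc2)c2c(=O)cc(-c3ccc(OCc4ccccc4)cc3)oc12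
A2 | alternative 1 | (2R,3S)-flavanone whose C3 aryl group carries a 4-benzyloxybenzoate ester ortho to a (triphenylphosphoranylidene)acetyl group | O=C1c2c(OCc3ccccc3)cc(OCc3ccccc3)cc2O[C@@H](c2ccc(OCc3ccccc3)cc2)[C@@H]1c1c(OS(=O)(=O)OCC(Cl)(Cl)Cl)cc(OCc2ccccc2)c(C(=O)C=P(c2ccccc2)(c2ccccc2)c2ccccc2)c1OC(=O)c1ccc(OCc2ccccc2)cc1
A3 | alternative 2 | 8-{2-[2,4-bis(benzyloxy)-6-(methoxymethoxy)phenyl]-2-oxoethyl}-2-[4-(benzyloxy)phenyl]-5,7-dihydroxy-4H-chromen-4-one | COCOc1cc(OCc2ccccc2)cc(OCc2ccccc2)c1C(=O)Cc1c(O)cc(O)c2c(=O)cc(-c3ccc(OCc4ccccc4)cc3)oc12
A4 | alternative 2 | methyl 3-{6-[4-(benzyloxy)phenyl]-2-{3-[2,4-bis(benzyloxy)-6-(methoxymethoxy)phenyl]-3-oxopropyl}-4-oxo-4H-pyran-3-yl}-3-oxopropanoate | COCOc1cc(OCc2ccccc2)cc(OCc2ccccc2)c1C(=O)CCc1oc(-c2ccc(OCc3ccccc3)cc2)cc(=O)c1C(=O)CC(=O)OC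
A5 | alternative 3 | (2R,3S)-pentabenzyl 7''-O-allyl biflavonoid | O=C1c2c(OCc3ccccc3)cc(OCc3ccccc3)cc2O[C@@H](c2ccc(OCc3ccccc3)cc2)[C@@H]1c1c(OCC=C)cc(OCc2ccccc2)c2c(=O)cc(-c3ccc(OCc4ccccc4)cc3)oc12
A6 | alternative 3 | (Z)-3-[4-(benzyloxy)phenyl]-3-{[3-(allyloxy)-5-(benzyloxy)-2-((2R,3S)-flavanon-3-yl)]phenoxy}acrylic acid, the flavanone being the 5,7,4'-tribenzyl ether | O=C1c2c(OCc3ccccc3)cc(OCc3ccccc3)cc2O[C@@H](c2ccc(OCc3ccccc3)cc2)[C@@H]1c1c(OCC=C)cc(OCc2ccccc2)cc1O/C(=C\C(=O)O)c1ccc(OCc2ccccc2)cc1
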